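**Strategy.** Everything rests on cutting ring C of the lower, catechin-type unit across C4–C3 and O1–C2. Its O1–C8a–C4a–C4H2 segment is the o-hydroxybenzyl motif of the phloroglucinol-type ring A, i.e. an ortho-quinone methide, and its trans C2-aryl/C3-oxygen pair is an (E)-β-acyloxystyrene. A chiral-acid-catalysed inverse-demand oxa-Diels–Alder reaction between a benzyl-protected salicyl alcohol and an (E)-styryl formate thus forms the C4–C3 bond, closes ring C and sets both stereocentres in one operation from two achiral pieces. The benzylated catechin so made is then joined through C8 to the C4 cation of an enantiopure 7,8-dioxygenated 2,3-trans-flavan-3,4-diol, and hydrogenolysis gives the target.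

Key step: step 11

Remark: flavan numbering (O1, C2, C3, C4, C4a, C5–C8, C8a; primed locants for ring B) is used for both units; the 7,8-dioxygenated unit is the upper unit and the catechin unit the lower unit; Bn = benzyl, MOM = methoxymethyl, TRIP = 3,3'-bis(2,4,6-triisopropylphenyl)-1,1'-binaphthyl-2,2'-diyl hydrogen phosphate.

**Upper unit**

Step 1
Reactants: 1 1-(2,3,4-trihydroxyphenyl)ethanone (gallacetophenone)
Product: 2 1-[3,4-bis(benzyloxy)-2-hydroxyphenyl]ethanone
Conditions: BnBr (2.1 equiv), K2CO3, DMF, rt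
Reagents that add atoms: benzyl bromide, BrCc1ccccc1
Why: Williamson etherification in which the two more acidic, non-chelated phenols (O3 and O4) react while the 2-OH, hydrogen-bonded to the ketone, should stay free under carbonate conditions.

Step 2
Reactants: 2 1-[3,4-bis(benzyloxy)-2-hydroxyphenyl]ethanone
Product: 3 1-[3,4-bis(benzyloxy)-2-(methoxymethoxy)phenyl]ethanone
Conditions: NaH, MOMCl, DMF, 0 °C to rt
Reagents that add atoms: chloromethyl methyl ether, COCCl
Why: Williamson-type O-alkylation of the sodium phenoxide masks the chelated phenol as a base-stable acetal, so that the later nucleophilic epoxidation is not diverted into Algar–Flynn–Oyamada chemistry.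

Step 3
Reactants: 3 1-[3,4-bis(benzyloxy)-2-(methoxymethoxy)phenyl]ethanone; 4 3,4-bis(benzyloxy)benzaldehyde
Product: 5 (E)-1-[3,4-bis(benzyloxy)-2-(methoxymethoxy)phenyl]-3-[3,4-bis(benzyloxy)phenyl]prop-2-en-1-one
Conditions: KOH, EtOH–THF, rt
Reagents that add atoms: none
Why: Claisen–Schmidt aldol condensation of the methyl ketone enolate with the non-enolisable aldehyde should give the thermodynamically favoured E enone, all ethers being stable to base.

Step 4
Reactants: 5 (E)-1-[3,4-bis(benzyloxy)-2-(methoxymethoxy)phenyl]-3-[3,4-bis(benzyloxy)phenyl]prop-2-en-1-one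
Product: 6 [3,4-bis(benzyloxy)-2-(methoxymethoxy)phenyl]{(2R,3S)-3-[3,4-bis(benzyloxy)phenyl]oxiran-2-yl}methanone
Conditions: poly-L-leucine, urea–H2O2, DBU, THF, rt
Reagents that add atoms: hydrogen peroxide (from its urea adduct), OO
Why: Juliá–Colonna epoxidation, in which hydroperoxide adds to the enone bound to the helical poly-L-leucine on one face only, should give the (αR,βS) epoxide (the future upper C3 and C2), trans because the enone is E.

Step 5
Reactants: 6 [3,4-bis(benzyloxy)-2-(methoxymethoxy)phenyl]{(2R,3S)-3-[3,4-bis(benzyloxy)phenyl]oxiran-2-yl}methanone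
Product: 7 (2R,3R)-7,8-bis(benzyloxy)-2-[3,4-bis(benzyloxy)phenyl]-3-hydroxychroman-4-one
Conditions: HCl (conc., cat.), MeOH–THF, 50 °C
Reagents that add atoms: none
Why: Acid methanolysis of the MOM acetal frees the phenol, which opens the epoxide 6-endo at the p-alkoxybenzylic carbon with inversion (βS becomes 2R) while the carbinol carbon keeps its configuration (3R), giving the 2,3-trans dihydroflavonol, which is also the thermodynamic isomer.

Step 6
Reactants: 7 (2R,3R)-7,8-bis(benzyloxy)-2-[3,4-bis(benzyloxy)phenyl]-3-hydroxychroman-4-one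
Product: 8 (2R,3S,4R)-7,8-bis(benzyloxy)-2-[3,4-bis(benzyloxy)phenyl]chromane-3,4-diol
Conditions: NaBH4, MeOH–THF, 0 °C
Reagents that add atoms: none
Why: Borohydride reduction of the C4 ketone should give mainly the 3,4-trans diol, and the C4 configuration is of no consequence because this centre is ionised in step 12.

**Lower unit**

Step 7
Reactants: 9 3,5-bis(benzyloxy)phenol
Product: 10 4,6-bis(benzyloxy)-2-hydroxybenzaldehyde
Conditions: MgCl2, Et3N, (CH2O)n, MeCN, reflux; then aq. HCl
Reagents that add atoms: formaldehyde (from paraformaldehyde), C=O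
Why: Magnesium-mediated ortho-formylation (Casnati–Skattebøl) delivers formaldehyde from the magnesium phenoxide to the ortho position only, and the two ortho positions of 9 are equivalent, so a single salicylaldehyde should form.

Step 8
Reactants: 10 4,6-bis(benzyloxy)-2-hydroxybenzaldehyde
Product: 11 3,5-bis(benzyloxy)-2-(hydroxymethyl)phenol
Conditions: NaBH4, THF–MeOH, 0 °C; pH 7 work-up
Reagents that add atoms: none
Why: Borohydride reduction of the aldehyde gives the salicyl alcohol that serves as the quinone methide precursor; it is kept away from acid and used at once.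

Step 9
Reactants: 4 3,4-bis(benzyloxy)benzaldehyde
Product: 12 (E)-3-[3,4-bis(benzyloxy)phenyl]prop-2-enal
Conditions: Ph3P=CHCHO, toluene, 80 °C
Reagents that add atoms: (triphenylphosphoranylidene)acetaldehyde, O=CC=P(c1ccccc1)(c1ccccc1)c1ccccc1
Why: Wittig olefination with the stabilised formyl ylide should give the E enal.

Step 10
Reactants: 12 (E)-3-[3,4-bis(benzyloxy)phenyl]prop-2-enal
Product: 13 (E)-2-[3,4-bis(benzyloxy)phenyl]ethenyl formate
Conditions: 30% H2O2, bis(2-nitrophenyl) diselenide (cat.), CH2Cl2, rt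
Reagents that add atoms: hydrogen peroxide, OO
Why: Baeyer–Villiger oxidation of the α,β-unsaturated aldehyde by the perseleninic acid formed in the flask, in which the electron-rich alkenyl group migrates in preference to hydrogen with retention of the E geometry, should give the enol formate.

Step 11
Reactants: 11 3,5-bis(benzyloxy)-2-(hydroxymethyl)phenol; 13 (E)-2-[3,4-bis(benzyloxy)phenyl]ethenyl formate
Product: 16 (2R,3S)-5,7-bis(benzyloxy)-2-[3,4-bis(benzyloxy)phenyl]chroman-3-ol, via ortho-quinone methide 14 (not isolated), via chroman-3-yl formate 15 (not isolated)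
Conditions: TRIP (10 mol %, handedness selected for the 2R,3S product), 4 Å MS, toluene, −30 °C, slow addition of 11 to 13 (3 equiv); then K2CO3, MeOH–THF, 0 °C
Reagents that add atoms: none
Why: The chiral phosphoric acid ionises the benzylic alcohol of 11, which is activated by three ring oxygens, to the ortho-quinone methide 14 held on the phosphate by a hydrogen bond, and this oxadiene (O=C8a–C4a=C4H2) adds across the alkene of 13 in an inverse-electron-demand oxa-Diels–Alder reaction that makes C4–C3 and O1–C2 of ring C in one event. The closest known reaction type is the chiral Brønsted acid-catalysed [4+2] cycloaddition of ortho-quinone methides from o-hydroxybenzyl alcohols with electron-rich styrenes. Ring C closes as a six-membered ring by [4+2] cycloaddition, in the asynchronous limit C4–C3 bond formation followed by collapse of the phenolic oxygen onto the p-benzyloxybenzylic cation at C2. C2 and C3 should come out trans because the E geometry of 13 is transferred by suprafacial addition (a rotating cation would converge on the same diequatorial trans product through formyloxy participation), and their absolute sense (2R,3S) is controlled by the phosphate, which covers one face of bound 14 while the aryl group of 13 takes the endo position. The step needs the regiochemistry C4 to C3 and O1 to C2, secured because the methide carbon bonds to the alkene carbon that leaves the positive charge on the carbon bearing the 3,4-bis(benzyloxy)phenyl group and not beside the weakly donating formyloxy group, and it needs the methide to form towards O1 only, secured because 11 has a single free phenol. Slow addition of 11 to excess 13 keeps Friedel–Crafts capture of 14 by the electron-rich rings low, and the formate is cleaved by mild methanolysis before isolation.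

**Union and deprotection**

Step 12
Reactants: 8 (2R,3S,4R)-7,8-bis(benzyloxy)-2-[3,4-bis(benzyloxy)phenyl]chromane-3,4-diol; 16 (2R,3S)-5,7-bis(benzyloxy)-2-[3,4-bis(benzyloxy)phenyl]chroman-3-ol
Product: 17 (2R,3S,4S)-7,8-bis(benzyloxy)-2-[3,4-bis(benzyloxy)phenyl]-4-{(2R,3S)-5,7-bis(benzyloxy)-2-[3,4-bis(benzyloxy)phenyl]-3-hydroxychroman-8-yl}chroman-3-ol
Conditions: TMSOTf (0.3 equiv), 16 (3 equiv), CH2Cl2, −40 °C
Reagents that add atoms: none
Why: Lewis acid-mediated Friedel–Crafts-type flavan-4-yl cation coupling of proanthocyanidin synthesis, in which the C4–OH of 8 ionises to a cation stabilised by the para 7-benzyloxy group and O1, and C8 of 16 (the more nucleophilic and less hindered free position of its ring A) attacks from the α face anti to the C3–OH, setting C4 as 4S (3,4-trans), while the excess of 16 suppresses self-condensation.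

Step 13
Reactants: 17 (2R,3S,4S)-7,8-bis(benzyloxy)-2-[3,4-bis(benzyloxy)phenyl]-4-{(2R,3S)-5,7-bis(benzyloxy)-2-[3,4-bis(benzyloxy)phenyl]-3-hydroxychroman-8-yl}chroman-3-ol
Product: 18 (2R,3S,4S)-2-(3,4-dihydroxyphenyl)-4-[(2R,3S)-2-(3,4-dihydroxyphenyl)-3,5,7-trihydroxychroman-8-yl]chromane-3,7,8-triol
Conditions: H2 (1 atm), Pd(OH)2/C, THF–MeOH–H2O, rt
Reagents that add atoms: none
Why: Hydrogenolysis of the eight benzyl ethers over Pd(OH)2/C under neutral conditions should leave the interflavan C4–C8 bond, both ring ethers and all five stereocentres untouched.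

**Compound list**

1 | 1-(2,3,4-trihydroxyphenyl)ethanone (gallacetophenone) | CC(=O)c1ccc(O)c(O)c1O | starting material
2 | 1-[3,4-bis(benzyloxy)-2-hydroxyphenyl]ethanone | CC(=O)c1ccc(OCc2ccccc2)c(OCc2ccccc2)c1O | intermediate
3 | 1-[3,4-bis(benzyloxy)-2-(methoxymethoxy)phenyl]ethanone | CC(=O)c1ccc(OCc2ccccc2)c(OCc2ccccc2)c1OCOC | intermediate
4 | 3,4-bis(benzyloxy)benzaldehyde | O=Cc1ccc(OCc2ccccc2)c(OCc2ccccc2)c1 | starting material
5 | (E)-1-[3,4-bis(benzyloxy)-2-(methoxymethoxy)phenyl]-3-[3,4-bis(benzyloxy)phenyl]prop-2-en-1-one | COCOc1c(C(=O)/C=C/c2ccc(OCc3ccccc3)c(OCc3ccccc3)c2)ccc(OCc2ccccc2)c1OCc1ccccc1 | intermediate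
6 | [3,4-bis(benzyloxy)-2-(methoxymethoxy)phenyl]{(2R,3S)-3-[3,4-bis(benzyloxy)phenyl]oxiran-2-yl}methanone | COCOc1c(C(=O)[C@@H]2O[C@H]2c2ccc(OCc3ccccc3)c(OCc3ccccc3)c2)ccc(OCc2ccccc2)c1OCc1ccccc1 | intermediate
7 | (2R,3R)-7,8-bis(benzyloxy)-2-[3,4-bis(benzyloxy)phenyl]-3-hydroxychroman-4-one | O=C1c2ccc(OCc3ccccc3)c(OCc3ccccc3)c2O[C@H](c2ccc(OCc3ccccc3)c(OCc3ccccc3)c2)[C@H]1O | intermediate
8 | (2R,3S,4R)-7,8-bis(benzyloxy)-2-[3,4-bis(benzyloxy)phenyl]chromane-3,4-diol | O[C@@H]1c2ccc(OCc3ccccc3)c(OCc3ccccc3)c2O[C@H](c2ccc(OCc3ccccc3)c(OCc3ccccc3)c2)[C@H]1O | intermediate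
9 | 3,5-bis(benzyloxy)phenol | Oc1cc(OCc2ccccc2)cc(OCc2ccccc2)c1 | starting material
10 | 4,6-bis(benzyloxy)-2-hydroxybenzaldehyde | O=Cc1c(O)cc(OCc2ccccc2)cc1OCc1ccccc1 | intermediate
11 | 3,5-bis(benzyloxy)-2-(hydroxymethyl)phenol | OCc1c(O)cc(OCc2ccccc2)cc1OCc1ccccc1 | intermediate
12 | (E)-3-[3,4-bis(benzyloxy)phenyl]prop-2-enal | O=C/C=C/c1ccc(OCc2ccccc2)c(OCc2ccccc2)c1 | intermediate
13 | (E)-2-[3,4-bis(benzyloxy)phenyl]ethenyl formate | O=CO/C=C/c1ccc(OCc2ccccc2)c(OCc2ccccc2)c1 | intermediate
14 | 3,5-bis(benzyloxy)-6-methylidenecyclohexa-2,4-dien-1-one (ortho-quinone methide, formed in the flask in step 11) | C=C1C(=O)C=C(OCc2ccccc2)C=C1OCc1ccccc1 | intermediate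
15 | (2R,3S)-5,7-bis(benzyloxy)-2-[3,4-bis(benzyloxy)phenyl]chroman-3-yl formate (formed in the flask in step 11) | O=CO[C@H]1Cc2c(OCc3ccccc3)cc(OCc3ccccc3)cc2O[C@@H]1c1ccc(OCc2ccccc2)c(OCc2ccccc2)c1 | intermediate
16 | (2R,3S)-5,7-bis(benzyloxy)-2-[3,4-bis(benzyloxy)phenyl]chroman-3-ol (5,7,3',4'-tetra-O-benzyl-(+)-catechin) | O[C@H]1Cc2c(OCc3ccccc3)cc(OCc3ccccc3)cc2O[C@@H]1c1ccc(OCc2ccccc2)c(OCc2ccccc2)c1 | intermediate
17 | (2R,3S,4S)-7,8-bis(benzyloxy)-2-[3,4-bis(benzyloxy)phenyl]-4-{(2R,3S)-5,7-bis(benzyloxy)-2-[3,4-bis(benzyloxy)phenyl]-3-hydroxychroman-8-yl}chroman-3-ol | c1ccccc1COc1ccc([C@H]2Oc3c(ccc(OCc4ccccc4)c3OCc3ccccc3)[C@@H](c3c(OCc4ccccc4)cc(OCc4ccccc4)c4c3O[C@H](c3ccc(OCc5ccccc5)c(OCc5ccccc5)c3)[C@@H](O)C4)[C@@H]2O)cc1OCc1ccccc1 | intermediate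
18 | (2R,3S,4S)-2-(3,4-dihydroxyphenyl)-4-[(2R,3S)-2-(3,4-dihydroxyphenyl)-3,5,7-trihydroxychroman-8-yl]chromane-3,7,8-triol | Oc1ccc([C@H]2Oc3c(ccc(O)c3O)[C@@H](c3c(O)cc(O)c4c3O[C@H](c3ccc(O)c(O)c3)[C@@H](O)C4)[C@@H]2O)cc1O | target

**Step count**

Total steps: 13. Longest linear sequence: 8 steps (steps 1–6, 12 and 13).

**Steps most likely to fail**

Step 11. Two processes may go wrong. The chiral acid may discriminate poorly between the two faces of the alkene, because the methide carbon of 14 carries no substituent that fixes its place in the catalyst pocket. The antipode of the acid that leads to the 2R,3S series has in any case to be fixed in a first run by comparison with 16 made by benzylation of natural (+)-catechin. In addition, acid-driven Friedel–Crafts capture of 14 by the electron-rich rings of 11 or 16 may compete with the cycloaddition. The fallback sets out from 11 and 13 and comes back to the route at 17. Compound 11 is heated with excess 13 in toluene at 110 °C without any acid. This is the known thermal dehydration of a salicyl alcohol to the neutral ortho-quinone methide 14 and its capture by a β-substituted electron-rich styrene, and it removes the Friedel–Crafts problem. It should give the trans adduct as a racemate, that is 15 together with its enantiomer (2S,3R)-5,7-bis(benzyloxy)-2-[3,4-bis(benzyloxy)phenyl]chroman-3-yl formate F1. The same methanolysis then gives 16 together with its enantiomer (2S,3R)-5,7-bis(benzyloxy)-2-[3,4-bis(benzyloxy)phenyl]chroman-3-ol F2. The racemate is used in step 12 in the same excess. The enantiopure cation from 8 converts it into 17 and the diastereomer (2R,3S,4S)-7,8-bis(benzyloxy)-2-[3,4-bis(benzyloxy)phenyl]-4-{(2S,3R)-5,7-bis(benzyloxy)-2-[3,4-bis(benzyloxy)phenyl]-3-hydroxychroman-8-yl}chroman-3-ol F3. These differ in physical properties and are separated by chromatography, so the lower unit is resolved by the upper one, and 17 goes on to step 13.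

Step 12. The 5-deoxy cation from 8 has no peri substituent, so attack may occur on both faces of C4 and give a 4α/4β mixture. The cation may also be captured by C6 of ring A of another molecule of 8 or by 17. The fallback sets out from 8 and comes back at 17, and uses neighbouring-group participation. Compound 8 is acetylated (Ac2O, pyridine, DMAP) to (2R,3R,4R)-7,8-bis(benzyloxy)-2-[3,4-bis(benzyloxy)phenyl]chromane-3,4-diyl diacetate F4, in which the C3 descriptor changes by priority only. Treatment with TMSOTf (cat.) and 16 (3 equiv) in CH2Cl2 at −40 °C ionises the C4 acetate, and the β-oriented C3 acetate bridges to C4 as an acetoxonium ion. C8 of 16 can then enter only from the α face, which should give the 3,4-trans product (2R,3S,4S)-7,8-bis(benzyloxy)-2-[3,4-bis(benzyloxy)phenyl]-4-{(2R,3S)-5,7-bis(benzyloxy)-2-[3,4-bis(benzyloxy)phenyl]-3-hydroxychroman-8-yl}chroman-3-yl acetate F5. Methanolysis (K2CO3, MeOH–THF) returns 17.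

Step 5. The epoxide carbon next to the 3,4-bis(benzyloxy)phenyl group may ionise before the phenol is unmasked. This would lead to solvolysis by methanol or chloride, loss of the trans selectivity and acyl migration.

**Further compounds**

F1 | step 11 | (2S,3R)-5,7-bis(benzyloxy)-2-[3,4-bis(benzyloxy)phenyl]chroman-3-yl formate | O=CO[C@@H]1Cc2c(OCc3ccccc3)cc(OCc3ccccc3)cc2O[C@H]1c1ccc(OCc2ccccc2)c(OCc2ccccc2)c1
F2 | step 11 | (2S,3R)-5,7-bis(benzyloxy)-2-[3,4-bis(benzyloxy)phenyl]chroman-3-ol | O[C@@H]1Cc2c(OCc3ccccc3)cc(OCc3ccccc3)cc2O[C@H]1c1ccc(OCc2ccccc2)c(OCc2ccccc2)c1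
F3 | step 11 | (2R,3S,4S)-7,8-bis(benzyloxy)-2-[3,4-bis(benzyloxy)phenyl]-4-{(2S,3R)-5,7-bis(benzyloxy)-2-[3,4-bis(benzyloxy)phenyl]-3-hydroxychroman-8-yl}chroman-3-ol | c1ccccc1COc1ccc([C@H]2Oc3c(ccc(OCc4ccccc4)c3OCc3ccccc3)[C@@H](c3c(OCc4ccccc4)cc(OCc4ccccc4)c4c3O[C@@H](c3ccc(OCc5ccccc5)c(OCc5ccccc5)c3)[C@H](O)C4)[C@@H]2O)cc1OCc1ccccc1
F4 | step 12 | (2R,3R,4R)-7,8-bis(benzyloxy)-2-[3,4-bis(benzyloxy)phenyl]chromane-3,4-diyl diacetate | CC(=O)O[C@@H]1c2ccc(OCc3ccccc3)c(OCc3ccccc3)c2O[C@H](c2ccc(OCc3ccccc3)c(OCc3ccccc3)c2)[C@H]1OC(C)=O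
F5 | step 12 | (2R,3S,4S)-7,8-bis(benzyloxy)-2-[3,4-bis(benzyloxy)phenyl]-4-{(2R,3S)-5,7-bis(benzyloxy)-2-[3,4-bis(benzyloxy)phenyl]-3-hydroxychroman-8-yl}chroman-3-yl acetate | c1ccccc1COc1ccc([C@H]2Oc3c(ccc(OCc4ccccc4)c3OCc3ccccc3)[C@@H](c3c(OCc4ccccc4)cc(OCc4ccccc4)c4c3O[C@H](c3ccc(OCc5ccccc5)c(OCc5ccccc5)c3)[C@@H](O)C4)[C@@H]2OC(C)=O)cc1OCc1ccccc1
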